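The meeting began with the late reading times, 4.00 d to 10.0 d, when L in the ash run is down to 1.7% and less, and the chair asked us to count what is left of Q, not what is made.

| flask | D | X | Z | remark | time |
|---|---|---|---|---|---|
| ash | 0.23 M | 0.48 M | 2.8 mM | run made earlier |  |
| cedar | 0.23 M | 0.76 M | 2.8 mM | run made earlier |  |
| flask | 0.23 M | 0.345 M | 2.8 mM |  | 15 d |

- ash (time / d: Q / %, L / %): 0.625: 38.4, 20.7; 1.04: 46.3, 14.8; 1.67: 51.4, 8.5; 2.50: 53.3, 5.1; 4.00: 53.0, 1.7; 6.00: 49.7, 1.1; 10.0: 42.8, 1.1
- cedar (time / d: Q / %, L / %): 0.625: 48.0, 24.7; 1.04: 57.7, 17.7; 1.67: 62.7, 9.4; 2.50: 65.4, 5.1; 4.00: 64.1, 2.0; 6.00: 60.1, 1.5; 10.0: 50.9, 0.2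

(readings scatter by 0.5 percentage points)

* the best time, 15 d at the latest, for Q
* the amount of Q, in percent of the D charged, at that time
* earliest time at which at least nineteen twentieths of that best amount are there, in d
* latest time at which they still are, in d

I reported that the fraction of Q left between those times gives a loss of 0.0356 d⁻¹ in the ash run and 0.0384 d⁻¹ in the cedar run. A colleague noted that these lie close, although [X] differs. Their mean, 0.0370 d⁻¹, was named the keeping rate: minus the logarithm of the fraction of Q left, per day.

The chair then asked for the window. I took the ash run as the shape, its [X] being nearer to this flask's 0.345 M. Its highest reading is 53.3% at 2.50 d. The share of that asked for in the window is passed on the way up near 1.58 d, by interpolation. From the reading at 4.00 d, the keeping rate brings Q back to that level at 5.23 d.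

For the height, I took the fraction of D not in Q at the highest reading of each run and carried its logarithm straight in [X] down to this flask, which gave 46.0%, with the times as in the ash run.

The forecast differs from this: 44.5% at 3.5 d, and a window from 1.9 d to 6 d, all later  and lower in amount, with the losses of Q and L taken as “neither depending on X”.

The flask gives 44.1% at 2.86 d, and the window runs from 1.59 d to 5.19 d.

    D + X ⇌ L (K = 4.50 M⁻¹, k = 0.500 M⁻¹ h⁻¹)
    D + X ⇌ Q (K = 91.0 M⁻¹, k = 0.180 M⁻¹ h⁻¹)
    L + Z ⇌ Q + Z, rate k3*[Z]*[L] forward; the back reaction follows from the equilibrium constant (k = 53.0 M⁻¹ h⁻¹)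
    X → J (k = 0.0430 h⁻¹)
    D ⇌ G (K = 0.690, k = 0.140 h⁻¹)
    2 Z → E (k = 82.0 M⁻¹ h⁻¹)

In this flask the half-life of X by its loss to J alone, 0.67 d, is longer than that of D by the step to Q alone at the charged concentrations, 0.47 d. At 2.86 d in this flask, X, charged at 0.345 M against 0.23 M of D, is down to 4.31% of its charge, and [J] is 0.222 M. Starting from 38.7% of Q at 7.50 d, the keeping rate gives 29.3% at 15.0 d, and the flask holds 29.8%. For a neighbour charged with 1.4 M of X, whose best is 77.0%, counting from 2.86 d as in this flask, the rate gives 49.1% at 15 d; the computed amount is 49.5%.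

All runs are calculated from invented constants; noise was put on by code.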